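**Retrosynthetic overview**
- The target comes from a silyl-protected 8-hydroxy germacranolide by methacryloylation of the only free hydroxyl and final desilylation.
- Key ring closure: an intramolecular Nozaki–Hiyama allylation (CrCl2) of an ω-formyl 3-(bromomethyl)butenolide forms the C7–C8 bond. This macrocyclization closes the ten-membered ring, moves the lactone double bond to the exocyclic position and sets C7 and C8.
- The cyclization precursor comes from a Negishi sp3–sp2 coupling (C3–C4) of an east alkylzinc (C8–C10, C1–C3, C14) with a west 5-(2-bromoalkenyl)butenolide (C4–C7, C11–C13, C15).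
- West fragment: butenolide by carbonylative lactonization of a Z-iodo allylic alcohol, made by asymmetric alkynylation of a β-bromo enal. East fragment: Evans allylation.
- Ring order: butenolide first (fragment stage), ten-membered carbocycle last.

Assumption: germacrane locants are used in the explanations (lactone oxygen on C6, ester on C8, CH2OH groups C14 on C10 and C15 on C4); the target is read as the 6S,7S,8R,10R isomer with the C4=C5 bond Z by CIP.

**East fragment**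

Step 1
Reactants: 1 methyl 4,4-dimethoxybutanoate
Product: 2 4,4-dimethoxybutanoic acid
Conditions: LiOH·H2O, THF/H2O, 25 °C; then aq. HCl to pH 4, 0 °C
Reagents that add atoms: lithium hydroxide [Li+].[OH-]
Why: Saponification under mild base leaves the dimethyl acetal intact, and cold, cautious acidification frees the acid without acetal loss.

Step 2
Reactants: 2 4,4-dimethoxybutanoic acid; 3 (4R)-4-benzyl-1,3-oxazolidin-2-one
Product: 5 (4R)-4-benzyl-3-(4,4-dimethoxybutanoyl)-1,3-oxazolidin-2-one, via pivalic mixed anhydride 4 (not isolated)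
Conditions: PivCl, Et3N, THF, −20 °C; then 3, LiCl, −20 → 25 °C
Reagents that add atoms: none
Why: N-acylation of the Evans auxiliary through the pivaloyl mixed anhydride with LiCl activation is a mild way to load an acid-sensitive acyl group.

Step 3
Reactants: 5 (4R)-4-benzyl-3-(4,4-dimethoxybutanoyl)-1,3-oxazolidin-2-one
Product: 7 (4R)-4-benzyl-3-[(2R)-2-(2,2-dimethoxyethyl)pent-4-enoyl]-1,3-oxazolidin-2-one, via sodium Z-enolate 6 (not isolated)
Conditions: NaN(SiMe3)2, THF, −78 °C; allyl iodide, −78 → −45 °C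
Reagents that add atoms: allyl iodide C=CCI
Why: Evans asymmetric alkylation, in which the chelated Z-enolate is allylated on the face opposite the benzyl group, sets C10 (R).

Step 4
Reactants: 7 (4R)-4-benzyl-3-[(2R)-2-(2,2-dimethoxyethyl)pent-4-enoyl]-1,3-oxazolidin-2-one
Product: 8 (2R)-2-(2,2-dimethoxyethyl)pent-4-en-1-ol
Conditions: LiBH4, MeOH (1 equiv), Et2O, 0 °C
Reagents that add atoms: none
Why: Reductive cleavage of the imide gives the primary alcohol (future C14 hydroxyl) and returns the auxiliary without touching the alkene, the acetal or C10.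

Step 5
Reactants: 8 (2R)-2-(2,2-dimethoxyethyl)pent-4-en-1-ol
Product: 9 tert-butyl{[(2R)-2-(2,2-dimethoxyethyl)pent-4-en-1-yl]oxy}dimethylsilane
Conditions: TBSCl, imidazole, DMF, 25 °C
Reagents that add atoms: tert-butyldimethylsilyl chloride CC(C)(C)[Si](C)(C)Cl
Why: Standard silylation of a primary alcohol; this TBS ether is kept until the last step.

Step 6
Reactants: 9 tert-butyl{[(2R)-2-(2,2-dimethoxyethyl)pent-4-en-1-yl]oxy}dimethylsilane
Product: 11 (4R)-4-({[tert-butyl(dimethyl)silyl]oxy}methyl)-6,6-dimethoxyhexan-1-ol, via B-alkyl-9-BBN adduct 10 (not isolated)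
Conditions: 9-BBN-H, THF, 0 → 25 °C; then NaOH, H2O2, 0 °C
Reagents that add atoms: hydrogen peroxide OO
Why: Anti-Markovnikov hydroboration–oxidation of the terminal alkene puts the hydroxyl on C3, and basic peroxide leaves the acetal and silyl ether intact.

Step 7
Reactants: 11 (4R)-4-({[tert-butyl(dimethyl)silyl]oxy}methyl)-6,6-dimethoxyhexan-1-ol
Product: 12 tert-butyl{[(2R)-2-(2,2-dimethoxyethyl)-5-iodopentyl]oxy}dimethylsilane
Conditions: I2, PPh3, imidazole, CH2Cl2, 0 °C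
Reagents that add atoms: iodine II
Why: Appel-type iodination gives the primary iodide needed for zinc insertion under neutral conditions.

**West fragment**

Step 8
Reactants: 13 tert-butyldimethyl(prop-2-yn-1-yloxy)silane
Product: 15 4-{[tert-butyl(dimethyl)silyl]oxy}-N-methoxy-N-methylbut-2-ynamide, via lithium acetylide 14 (not isolated)
Conditions: n-BuLi, THF, −78 °C; then MeN(OMe)COCl, −78 → 0 °C
Reagents that add atoms: N-methoxy-N-methylcarbamoyl chloride CON(C)C(Cl)=O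
Why: Acylation of the lithium acetylide with the Weinreb carbamoyl chloride gives the alkynyl Weinreb amide (C6, C5, C4, C15) in one step.

Step 9
Reactants: 15 4-{[tert-butyl(dimethyl)silyl]oxy}-N-methoxy-N-methylbut-2-ynamide
Product: 17 (2E)-4-{[tert-butyl(dimethyl)silyl]oxy}-N-methoxy-N-methyl-3-(tributylstannyl)but-2-enamide, via alkenylcopper adduct 16 (not isolated)
Conditions: Bu3SnH, LiN(iPr)2, THF, −40 °C; CuBr·SMe2, −78 °C; then 15, MeOH, −78 °C
Reagents that add atoms: tributyltin hydride CCCC[SnH](CCCC)CCCC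
Why: Piers stannylcupration adds the stannylcopper reagent syn across the ynamide and in situ protonation at −78 °C gives the kinetic E adduct, so tin is trans and CH2OTBS (C15) cis to the carbonyl carbon (C6).

Step 10
Reactants: 17 (2E)-4-{[tert-butyl(dimethyl)silyl]oxy}-N-methoxy-N-methyl-3-(tributylstannyl)but-2-enamide
Product: 18 (2E)-3-bromo-4-{[tert-butyl(dimethyl)silyl]oxy}-N-methoxy-N-methylbut-2-enamide
Conditions: Br2, CH2Cl2, −78 °C
Reagents that add atoms: bromine BrBr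
Why: Bromodestannylation (ipso substitution at the C–Sn bond) proceeds with retention, so the alkene geometry needed for C4=C5 is fixed here.

Step 11
Reactants: 18 (2E)-3-bromo-4-{[tert-butyl(dimethyl)silyl]oxy}-N-methoxy-N-methylbut-2-enamide
Product: 20 (2E)-3-bromo-4-{[tert-butyl(dimethyl)silyl]oxy}but-2-enal, via aluminium hemiaminal 19 (not isolated)
Conditions: iBu2AlH, THF, −78 °C; aq. potassium sodium tartrate
Reagents that add atoms: none
Why: Weinreb amide reduction stops at the aldehyde because the chelated aluminium hemiaminal survives until work-up.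

Step 12
Reactants: 20 (2E)-3-bromo-4-{[tert-butyl(dimethyl)silyl]oxy}but-2-enal; 21 1-methoxy-4-[(prop-2-yn-1-yloxy)methyl]benzene
Product: 23 (2E,4S)-2-bromo-1-{[tert-butyl(dimethyl)silyl]oxy}-7-[(4-methoxyphenyl)methoxy]hept-2-en-5-yn-4-ol, via alkynyl(methyl)zinc 22 (not isolated)
Conditions: Me2Zn, (R,R)-ProPhenol (20 mol%), Ph3PO (40 mol%), toluene, 0 °C
Reagents that add atoms: none
Why: Zn–ProPhenol (Trost) catalytic asymmetric alkynylation works best on α,β-unsaturated aldehydes, and the (R,R)-ligand is expected to deliver the alkynyl group to the Re face, setting C6 (S in this compound).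

Step 13
Reactants: 23 (2E,4S)-2-bromo-1-{[tert-butyl(dimethyl)silyl]oxy}-7-[(4-methoxyphenyl)methoxy]hept-2-en-5-yn-4-ol
Product: 25 (2E,4S,5Z)-2-bromo-1-{[tert-butyl(dimethyl)silyl]oxy}-6-iodo-7-[(4-methoxyphenyl)methoxy]hepta-2,5-dien-4-ol, via cyclic alkenylaluminate 24 (not isolated)
Conditions: NaAlH2(OCH2CH2OMe)2, THF, −20 → 0 °C; then I2, −78 °C
Reagents that add atoms: iodine II
Why: Hydroxyl-directed trans-hydroalumination of the propargylic alcohol puts H on C7 and Al on C11, and iodinolysis with retention gives the Z-vinyl iodide with iodine cis to the carbinol while the vinyl bromide is inert.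

Step 14
Reactants: 25 (2E,4S,5Z)-2-bromo-1-{[tert-butyl(dimethyl)silyl]oxy}-6-iodo-7-[(4-methoxyphenyl)methoxy]hepta-2,5-dien-4-ol
Product: 26 (5R)-5-[(1E)-2-bromo-3-{[tert-butyl(dimethyl)silyl]oxy}prop-1-en-1-yl]-3-{[(4-methoxyphenyl)methoxy]methyl}furan-2(5H)-one
Conditions: PdCl2(PPh3)2 (5 mol%), CO (1 atm), K2CO3, THF, 25 °C
Reagents that add atoms: carbon monoxide [C-]#[O+]
Why: Palladium-catalysed carbonylative lactonization: zerovalent palladium inserts into the C–I bond much faster than into C–Br, and CO insertion with capture by the cis hydroxyl closes the butenolide without touching C6.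

**Fragment union and endgame**

Step 15
Reactants: 12 tert-butyl{[(2R)-2-(2,2-dimethoxyethyl)-5-iodopentyl]oxy}dimethylsilane; 26 (5R)-5-[(1E)-2-bromo-3-{[tert-butyl(dimethyl)silyl]oxy}prop-1-en-1-yl]-3-{[(4-methoxyphenyl)methoxy]methyl}furan-2(5H)-one
Product: 28 (5S)-5-[(1Z,6R)-2,6-bis({[tert-butyl(dimethyl)silyl]oxy}methyl)-8,8-dimethoxyoct-1-en-1-yl]-3-{[(4-methoxyphenyl)methoxy]methyl}furan-2(5H)-one, via alkylzinc iodide 27 (not isolated)
Conditions: 12, Zn dust (BrCH2CH2Br, Me3SiCl activation), LiCl, THF, 40 °C; then 26, PdCl2(dppf) (5 mol%), THF, 25 °C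
Reagents that add atoms: none
Why: Negishi sp3–sp2 cross-coupling needs no base (the γ-proton of the butenolide is base-sensitive), tolerates lactone, acetal and ethers, and proceeds with retention of alkene geometry so that C3 ends up trans to C6.

Step 16
Reactants: 28 (5S)-5-[(1Z,6R)-2,6-bis({[tert-butyl(dimethyl)silyl]oxy}methyl)-8,8-dimethoxyoct-1-en-1-yl]-3-{[(4-methoxyphenyl)methoxy]methyl}furan-2(5H)-one
Product: 29 (5S)-5-[(1Z,6R)-2,6-bis({[tert-butyl(dimethyl)silyl]oxy}methyl)-8,8-dimethoxyoct-1-en-1-yl]-3-(hydroxymethyl)furan-2(5H)-one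
Conditions: DDQ, CH2Cl2/pH 7 buffer, 0 °C
Reagents that add atoms: none
Why: Oxidative PMB ether cleavage is neutral and leaves the TBS ethers, the acetal and the butenolide intact.

Step 17
Reactants: 29 (5S)-5-[(1Z,6R)-2,6-bis({[tert-butyl(dimethyl)silyl]oxy}methyl)-8,8-dimethoxyoct-1-en-1-yl]-3-(hydroxymethyl)furan-2(5H)-one
Product: 30 (5S)-3-(bromomethyl)-5-[(1Z,6R)-2,6-bis({[tert-butyl(dimethyl)silyl]oxy}methyl)-8,8-dimethoxyoct-1-en-1-yl]furan-2(5H)-one
Conditions: CBr4, PPh3, CH2Cl2, 0 °C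
Reagents that add atoms: carbon tetrabromide BrC(Br)(Br)Br
Why: Appel bromination converts the allylic alcohol into the allylic bromide under neutral conditions compatible with the base-sensitive butenolide.

Step 18
Reactants: 30 (5S)-3-(bromomethyl)-5-[(1Z,6R)-2,6-bis({[tert-butyl(dimethyl)silyl]oxy}methyl)-8,8-dimethoxyoct-1-en-1-yl]furan-2(5H)-one
Product: 32 (3R,7Z)-8-[(2S)-4-(bromomethyl)-5-oxo-2,5-dihydrofuran-2-yl]-3,7-bis({[tert-butyl(dimethyl)silyl]oxy}methyl)oct-7-enal, via collidinium salt 31 (not isolated)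
Conditions: Et3SiOTf, 2,4,6-collidine, CH2Cl2, 0 °C; then H2O
Reagents that add atoms: water O
Why: Chemoselective acetal cleavage under non-acidic conditions (silyl triflate and collidine give a pyridinium intermediate that water hydrolyses) frees the aldehyde while the primary and allylic TBS ethers survive.

Step 19
Reactants: 32 (3R,7Z)-8-[(2S)-4-(bromomethyl)-5-oxo-2,5-dihydrofuran-2-yl]-3,7-bis({[tert-butyl(dimethyl)silyl]oxy}methyl)oct-7-enal
Product: 34 (3aS,4R,6R,10Z,11aS)-6,10-bis({[tert-butyl(dimethyl)silyl]oxy}methyl)-4-hydroxy-3-methylidene-3a,4,5,6,7,8,9,11a-octahydrocyclodeca[b]furan-2(3H)-one, via allylchromium dichloride 33 (not isolated)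
Conditions: CrCl2 (8 equiv), THF, 2 mM (slow addition of 32), 25 °C; aq. NH4Cl
Reagents that add atoms: none
Why: Intramolecular Nozaki–Hiyama allylation (macrocyclization): the allylchromium, whose geometry is fixed by the butenolide ring, attacks the aldehyde through its γ-carbon C7 anti to the C6 substituent in a chair transition state with the aldehyde chain equatorial, which gives the trans-lactone (7S) and the anti C7/C8 relationship (8R) as the ten-membered ring closes.

Step 20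
Reactants: 34 (3aS,4R,6R,10Z,11aS)-6,10-bis({[tert-butyl(dimethyl)silyl]oxy}methyl)-4-hydroxy-3-methylidene-3a,4,5,6,7,8,9,11a-octahydrocyclodeca[b]furan-2(3H)-one
Product: 35 (3aS,4R,6R,10Z,11aS)-6,10-bis({[tert-butyl(dimethyl)silyl]oxy}methyl)-3-methylidene-2-oxo-2,3,3a,4,5,6,7,8,9,11a-decahydrocyclodeca[b]furan-4-yl 2-methylprop-2-enoate
Conditions: methacrylic anhydride, Et3N, DMAP (cat.), CH2Cl2, 0 → 25 °C
Reagents that add atoms: methacrylic anhydride CC(=C)C(=O)OC(=O)C(C)=C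
Why: DMAP-catalysed acylation of the only free hydroxyl installs the methacrylate with retention at C8.

Step 21
Reactants: 35 (3aS,4R,6R,10Z,11aS)-6,10-bis({[tert-butyl(dimethyl)silyl]oxy}methyl)-3-methylidene-2-oxo-2,3,3a,4,5,6,7,8,9,11a-decahydrocyclodeca[b]furan-4-yl 2-methylprop-2-enoate
Product: 36 (3aS,4R,6R,10Z,11aS)-6,10-bis(hydroxymethyl)-3-methylidene-2-oxo-2,3,3a,4,5,6,7,8,9,11a-decahydrocyclodeca[b]furan-4-yl 2-methylprop-2-enoate
Conditions: HF·pyridine, pyridine/THF, 0 → 25 °C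
Reagents that add atoms: none
Why: Fluoride desilylation under mildly acidic, non-nucleophilic conditions removes both TBS ethers without adding to the methacrylate or the α-methylene lactone.

**Compound list**

1 | methyl 4,4-dimethoxybutanoate | COC(=O)CCC(OC)OC | starting material
2 | 4,4-dimethoxybutanoic acid | OC(=O)CCC(OC)OC | intermediate
3 | (4R)-4-benzyl-1,3-oxazolidin-2-one | O=C1N[C@H](Cc2ccccc2)CO1 | starting material
4 | 4,4-dimethoxybutanoic 2,2-dimethylpropanoic anhydride | COC(OC)CCC(=O)OC(=O)C(C)(C)C | intermediate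
5 | (4R)-4-benzyl-3-(4,4-dimethoxybutanoyl)-1,3-oxazolidin-2-one | COC(OC)CCC(=O)N1[C@H](Cc2ccccc2)COC1=O | intermediate
6 | sodium (1Z)-1-[(4R)-4-benzyl-2-oxo-1,3-oxazolidin-3-yl]-4,4-dimethoxybut-1-en-1-olate | [Na+].COC(OC)C/C=C(\[O-])N1[C@H](Cc2ccccc2)COC1=O | intermediate
7 | (4R)-4-benzyl-3-[(2R)-2-(2,2-dimethoxyethyl)pent-4-enoyl]-1,3-oxazolidin-2-one | COC(OC)C[C@H](C(=O)N1[C@H](Cc2ccccc2)COC1=O)CC=C | intermediate
8 | (2R)-2-(2,2-dimethoxyethyl)pent-4-en-1-ol | COC(OC)C[C@H](CO)CC=C | intermediate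
9 | tert-butyl{[(2R)-2-(2,2-dimethoxyethyl)pent-4-en-1-yl]oxy}dimethylsilane | COC(OC)C[C@H](CO[Si](C)(C)C(C)(C)C)CC=C | intermediate
10 | 9-[(4R)-4-({[tert-butyl(dimethyl)silyl]oxy}methyl)-6,6-dimethoxyhexyl]-9-borabicyclo[3.3.1]nonane | COC(OC)C[C@H](CO[Si](C)(C)C(C)(C)C)CCCB1C2CCCC1CCC2 | intermediate
11 | (4R)-4-({[tert-butyl(dimethyl)silyl]oxy}methyl)-6,6-dimethoxyhexan-1-ol | COC(OC)C[C@H](CO[Si](C)(C)C(C)(C)C)CCCO | intermediate
12 | tert-butyl{[(2R)-2-(2,2-dimethoxyethyl)-5-iodopentyl]oxy}dimethylsilane | COC(OC)C[C@H](CO[Si](C)(C)C(C)(C)C)CCCI | intermediate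
13 | tert-butyldimethyl(prop-2-yn-1-yloxy)silane | C#CCO[Si](C)(C)C(C)(C)C | starting material
14 | lithium 3-{[tert-butyl(dimethyl)silyl]oxy}prop-1-yn-1-ide | [Li]C#CCO[Si](C)(C)C(C)(C)C | intermediate
15 | 4-{[tert-butyl(dimethyl)silyl]oxy}-N-methoxy-N-methylbut-2-ynamide | CON(C)C(=O)C#CCO[Si](C)(C)C(C)(C)C | intermediate
16 | {(1Z)-3-{[tert-butyl(dimethyl)silyl]oxy}-1-[methoxy(methyl)carbamoyl]-2-(tributylstannyl)prop-1-en-1-yl}copper | CON(C)C(=O)/C([Cu])=C(/[Sn](CCCC)(CCCC)CCCC)CO[Si](C)(C)C(C)(C)C | intermediate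
17 | (2E)-4-{[tert-butyl(dimethyl)silyl]oxy}-N-methoxy-N-methyl-3-(tributylstannyl)but-2-enamide | CON(C)C(=O)/C=C(/[Sn](CCCC)(CCCC)CCCC)CO[Si](C)(C)C(C)(C)C | intermediate
18 | (2E)-3-bromo-4-{[tert-butyl(dimethyl)silyl]oxy}-N-methoxy-N-methylbut-2-enamide | CON(C)C(=O)/C=C(/Br)CO[Si](C)(C)C(C)(C)C | intermediate
19 | diisobutylaluminium (2E)-3-bromo-4-{[tert-butyl(dimethyl)silyl]oxy}-1-[methoxy(methyl)amino]but-2-en-1-olate (C1 epimers) | CON(C)C(O[Al](CC(C)C)CC(C)C)/C=C(/Br)CO[Si](C)(C)C(C)(C)C | intermediate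
20 | (2E)-3-bromo-4-{[tert-butyl(dimethyl)silyl]oxy}but-2-enal | O=C/C=C(/Br)CO[Si](C)(C)C(C)(C)C | intermediate
21 | 1-methoxy-4-[(prop-2-yn-1-yloxy)methyl]benzene | C#CCOCc1ccc(OC)cc1 | starting material
22 | methyl{3-[(4-methoxyphenyl)methoxy]prop-1-yn-1-yl}zinc | C[Zn]C#CCOCc1ccc(OC)cc1 | intermediate
23 | (2E,4S)-2-bromo-1-{[tert-butyl(dimethyl)silyl]oxy}-7-[(4-methoxyphenyl)methoxy]hept-2-en-5-yn-4-ol | Br/C(CO[Si](C)(C)C(C)(C)C)=C/[C@H](O)C#CCOCc1ccc(OC)cc1 | intermediate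
24 | sodium (5R)-5-[(1E)-2-bromo-3-{[tert-butyl(dimethyl)silyl]oxy}prop-1-en-1-yl]-2,2-bis(2-methoxyethoxy)-3-{[(4-methoxyphenyl)methoxy]methyl}-2,5-dihydro-1,2-oxaluminol-2-uide | [Na+].COCCO[Al-]1(OCCOC)O[C@@H](/C=C(/Br)CO[Si](C)(C)C(C)(C)C)C=C1COCc1ccc(OC)cc1 | intermediate
25 | (2E,4S,5Z)-2-bromo-1-{[tert-butyl(dimethyl)silyl]oxy}-6-iodo-7-[(4-methoxyphenyl)methoxy]hepta-2,5-dien-4-ol | Br/C(CO[Si](C)(C)C(C)(C)C)=C/[C@H](O)/C=C(\I)COCc1ccc(OC)cc1 | intermediate
26 | (5R)-5-[(1E)-2-bromo-3-{[tert-butyl(dimethyl)silyl]oxy}prop-1-en-1-yl]-3-{[(4-methoxyphenyl)methoxy]methyl}furan-2(5H)-one | Br/C(CO[Si](C)(C)C(C)(C)C)=C/[C@@H]1OC(=O)C(COCc2ccc(OC)cc2)=C1 | intermediate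
27 | iodo[(4R)-4-({[tert-butyl(dimethyl)silyl]oxy}methyl)-6,6-dimethoxyhexyl]zinc | COC(OC)C[C@H](CO[Si](C)(C)C(C)(C)C)CCC[Zn]I | intermediate
28 | (5S)-5-[(1Z,6R)-2,6-bis({[tert-butyl(dimethyl)silyl]oxy}methyl)-8,8-dimethoxyoct-1-en-1-yl]-3-{[(4-methoxyphenyl)methoxy]methyl}furan-2(5H)-one | COC(OC)C[C@H](CO[Si](C)(C)C(C)(C)C)CCC/C(CO[Si](C)(C)C(C)(C)C)=C/[C@@H]1OC(=O)C(COCc2ccc(OC)cc2)=C1 | intermediate
29 | (5S)-5-[(1Z,6R)-2,6-bis({[tert-butyl(dimethyl)silyl]oxy}methyl)-8,8-dimethoxyoct-1-en-1-yl]-3-(hydroxymethyl)furan-2(5H)-one | COC(OC)C[C@H](CO[Si](C)(C)C(C)(C)C)CCC/C(CO[Si](C)(C)C(C)(C)C)=C/[C@@H]1OC(=O)C(CO)=C1 | intermediate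
30 | (5S)-3-(bromomethyl)-5-[(1Z,6R)-2,6-bis({[tert-butyl(dimethyl)silyl]oxy}methyl)-8,8-dimethoxyoct-1-en-1-yl]furan-2(5H)-one | COC(OC)C[C@H](CO[Si](C)(C)C(C)(C)C)CCC/C(CO[Si](C)(C)C(C)(C)C)=C/[C@@H]1OC(=O)C(CBr)=C1 | intermediate
31 | 1-{(3R,7Z)-8-[(2S)-4-(bromomethyl)-5-oxo-2,5-dihydrofuran-2-yl]-3,7-bis({[tert-butyl(dimethyl)silyl]oxy}methyl)-1-methoxyoct-7-en-1-yl}-2,4,6-trimethylpyridinium trifluoromethanesulfonate (C1 epimers) | COC(C[C@H](CO[Si](C)(C)C(C)(C)C)CCC/C(CO[Si](C)(C)C(C)(C)C)=C/[C@@H]1OC(=O)C(CBr)=C1)[n+]1c(C)cc(C)cc1C.[O-]S(=O)(=O)C(F)(F)F | intermediate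
32 | (3R,7Z)-8-[(2S)-4-(bromomethyl)-5-oxo-2,5-dihydrofuran-2-yl]-3,7-bis({[tert-butyl(dimethyl)silyl]oxy}methyl)oct-7-enal | O=CC[C@H](CO[Si](C)(C)C(C)(C)C)CCC/C(CO[Si](C)(C)C(C)(C)C)=C/[C@@H]1OC(=O)C(CBr)=C1 | intermediate
33 | dichloro({(5S)-5-[(1Z,6R)-2,6-bis({[tert-butyl(dimethyl)silyl]oxy}methyl)-8-oxooct-1-en-1-yl]-2-oxo-2,5-dihydrofuran-3-yl}methyl)chromium | O=CC[C@H](CO[Si](C)(C)C(C)(C)C)CCC/C(CO[Si](C)(C)C(C)(C)C)=C/[C@@H]1OC(=O)C(C[Cr](Cl)Cl)=C1 | intermediate
34 | (3aS,4R,6R,10Z,11aS)-6,10-bis({[tert-butyl(dimethyl)silyl]oxy}methyl)-4-hydroxy-3-methylidene-3a,4,5,6,7,8,9,11a-octahydrocyclodeca[b]furan-2(3H)-one | O[C@@H]1C[C@H](CO[Si](C)(C)C(C)(C)C)CCC/C(CO[Si](C)(C)C(C)(C)C)=C/[C@@H]2OC(=O)C(=C)[C@H]21 | intermediate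
35 | (3aS,4R,6R,10Z,11aS)-6,10-bis({[tert-butyl(dimethyl)silyl]oxy}methyl)-3-methylidene-2-oxo-2,3,3a,4,5,6,7,8,9,11a-decahydrocyclodeca[b]furan-4-yl 2-methylprop-2-enoate | C=C(C)C(=O)O[C@@H]1C[C@H](CO[Si](C)(C)C(C)(C)C)CCC/C(CO[Si](C)(C)C(C)(C)C)=C/[C@@H]2OC(=O)C(=C)[C@H]21 | intermediate
36 | (3aS,4R,6R,10Z,11aS)-6,10-bis(hydroxymethyl)-3-methylidene-2-oxo-2,3,3a,4,5,6,7,8,9,11a-decahydrocyclodeca[b]furan-4-yl 2-methylprop-2-enoate | C=C(C)C(=O)O[C@@H]1C[C@H](CO)CCC/C(CO)=C/[C@@H]2OC(=O)C(=C)[C@H]21 | target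

Note: the descriptor of C6 changes along the route (S in 23 and 25, R in 24 and 26, S from 28 on) only because CIP priorities change; the spatial arrangement set in step 12 is never touched.

**Step count and weak points**

Total step count: 21. Longest linear sequence: 14 steps (steps 8–14, then 15–21; the east sequence 1–7, then 15–21, is equally long).

The three steps most likely to fail:

Step 19 (macrocyclization). The chromium-mediated closure has to form a ten-membered ring, and the tether may override the chair preference that normally gives the anti C7/C8 relationship; a cis-fused product or oligomers are also possible. The fallback sets out from 32: if the closure gives mainly the C8-epimeric alcohol, (3aS,4S,6R,10Z,11aS)-6,10-bis({[tert-butyl(dimethyl)silyl]oxy}methyl)-4-hydroxy-3-methylidene-3a,4,5,6,7,8,9,11a-octahydrocyclodeca[b]furan-2(3H)-one F1, it is esterified with inversion under Mitsunobu conditions (methacrylic acid, PPh3, diisopropyl azodicarboxylate, toluene, 0 °C). This corrects C8 and installs the methacrylate in one operation, replaces the acylation of step 20 and comes back to the route at 35.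

Step 14 (carbonylative lactonization). The γ-proton of the new 5-alkenylbutenolide is acidic, so K2CO3 may epimerize C6 or move the alkene into the 5-ylidene position, and zerovalent palladium may ionize the allylic lactone. The fallback sets out from 25 and avoids both palladium and carbonate: iodine–magnesium exchange with iPrMgCl·LiCl (2.2 equiv, THF, −40 °C; the first equivalent forms the alkoxide and the vinyl bromide is not exchanged), then CO2 and acidification to pH 3. The Z-hydroxy acid lactonizes spontaneously, so the detour makes no new isolated compound (F0) and comes back at 26.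

Step 15 (Negishi coupling). The hindered 2-bromoalkene may couple slowly, and the allylic lactone is exposed to zerovalent palladium. The fallback sets out from 23 and the zinc reagent 27 and changes the order of events, so that the coupling is done before the lactone exists. Coupling with Pd(OAc)2/SPhos (THF, 25 °C, tolerant of the free hydroxyl) gives the enynol (4S,5Z,10R)-6,10-bis({[tert-butyl(dimethyl)silyl]oxy}methyl)-12,12-dimethoxy-1-[(4-methoxyphenyl)methoxy]dodec-5-en-2-yn-4-ol F2. NaAlH2(OCH2CH2OMe)2 then I2 gives the iododienol (2Z,4S,5Z,10R)-6,10-bis({[tert-butyl(dimethyl)silyl]oxy}methyl)-2-iodo-12,12-dimethoxy-1-[(4-methoxyphenyl)methoxy]dodeca-2,5-dien-4-ol F3. Carbonylative lactonization (PdCl2(PPh3)2, CO, K2CO3, THF) then comes back to the route at 28.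

**Further compounds**

F1 | step 19 | (3aS,4S,6R,10Z,11aS)-6,10-bis({[tert-butyl(dimethyl)silyl]oxy}methyl)-4-hydroxy-3-methylidene-3a,4,5,6,7,8,9,11a-octahydrocyclodeca[b]furan-2(3H)-one | O[C@H]1C[C@H](CO[Si](C)(C)C(C)(C)C)CCC/C(CO[Si](C)(C)C(C)(C)C)=C/[C@@H]2OC(=O)C(=C)[C@H]21
F0 | step 14 | none | none
F2 | step 15 | (4S,5Z,10R)-6,10-bis({[tert-butyl(dimethyl)silyl]oxy}methyl)-12,12-dimethoxy-1-[(4-methoxyphenyl)methoxy]dodec-5-en-2-yn-4-ol | COC(OC)C[C@H](CO[Si](C)(C)C(C)(C)C)CCC/C(CO[Si](C)(C)C(C)(C)C)=C/[C@H](O)C#CCOCc1ccc(OC)cc1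
F3 | step 15 | (2Z,4S,5Z,10R)-6,10-bis({[tert-butyl(dimethyl)silyl]oxy}methyl)-2-iodo-12,12-dimethoxy-1-[(4-methoxyphenyl)methoxy]dodeca-2,5-dien-4-ol | COC(OC)C[C@H](CO[Si](C)(C)C(C)(C)C)CCC/C(CO[Si](C)(C)C(C)(C)C)=C/[C@H](O)/C=C(\I)COCc1ccc(OC)cc1
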